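## The problem

Atoms are numbered in the order of the target SMILES string (C1 methyl to C38, oxygens counted). Compound 50 is a pentacyclic spirotetronate. It has a trans-fused decalin (ring A: C2–C6 and C38; ring B: C5–C9 and C36, with the C7=C8 alkene). It has a cyclohexene ring C (C15, C17=C18, C21, C26, C27) spiro-fused at C27 to the 3-acyl tetronic acid ring D. An 11-membered carbocycle runs C9–C10–C12=C13–C14–C15–C27–C32=C31–C34–C36.

There are ten stereocentres and one E-alkene. C36 and C15 are quaternary, and C15 is vicinal to the spiro carbon C27. The C2 methyl is axial on ring A, which is the opposite of what a chair-like Diels–Alder closure of the decalin prefers. One cycloaddition can set C5, C6, C9 and C36 together, but C2 and C10 are brought in beforehand and must not steer it to the wrong face. In ring C, C15 can be fixed first and then relay to C21 and C27; C23 is remote and needs a reagent.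

The acyl tetronic acid is a strong acid, and its O-methyl ether is electrophilic at C32 and at the methyl group. The C19 allylic alcohol and the C23 alcohol need protection. The strained macrocycle must be closed without touching C10 or the two ring alkenes.

The 11-membered ring holds a single isolated E-alkene, C12=C13, with sp3 neighbours on both sides (C10 and C14). Replacing it by CH2–SO2–CH2 gives a 12-membered thiacycle that can be closed by S-alkylation. Because C36 is quaternary and C31 fully substituted, the two sulfone α-methylenes are the only acidic C–H bonds once the tetronate is ionised.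

## Retrosynthesis

**50 from 49.** Only the O20 and O25 MOM ethers are removed. MOM survives every base, hydride, fluoride and oxidant used earlier, so one acid step at the end suffices. The forward step must cleave two acetals without ionising the C19 allylic position.

**49 from 46 (key step).** The C12=C13 alkene is cut back to a sulfone with sulfur between C12 and C13. A direct C–C closure of the 11-membered ring (olefin metathesis, or acylation at C31–C34) would have to pay the medium-ring strain in the bond-forming step. The sulfone route closes a 12-membered ring at sulfur and then contracts it. The reaction is run on the free tetronic acid 46 rather than on its methyl ether 45. As the potassium salt, C32 and C34 are no longer electrophilic towards the C13 and C12 carbanions, each of which sits in a 1,5-relationship to one of them. The forward reaction must give the E-alkene.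

**46 from 42, through 44 and 45.** The C13–S bond is cut to a C12 thiolate and a C13 mesylate. Sulfur is placed on C12 because a C13 thiolate could add to C32 through a six-membered ring. The precursor 42 is acyclic at this point and comes from seco ketone 37 by unmasking two orthogonal silyl ethers (TBS on O-C12, TBDPS on O-C13). The forward reaction is a 12-membered closure at high dilution.

**37 from 34 and 10.** The C31–C34 bond is cut to the C31-lithiated tetronate methyl ether and the C34 aldehyde. This divides the molecule into two halves of similar size, each carrying its own stereocentres. The forward reaction is addition of a vinyl-lithium to a neopentyl aldehyde; the new C34 carbinol is oxidised, so its configuration does not matter.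

**10 from 9; 9 from 8 and 4.** The C5–C6 and C9–C36 bonds are cut in an intramolecular Diels–Alder reaction of an (E,E,E)-2-methyl-trienal. This is the shortest way to four contiguous centres including quaternary C36. Its weakness is that the tether wants the C2 methyl equatorial, so the reaction is run under catalyst control. Trienal 9 is cut at C7–C8 into iodo-enal 8 (from (S)-citronellal 5, which brings C2) and alkenylboronate 4 (from Roche ester 1, which brings C10).

**34 from 29 and 30.** The C27–C32 and O28–C29 bonds are cut: the tetronate is built on the C27 ketone from methyl propiolate and methoxide. The forward addition must come from the face of the C16 methyl; the C14 arm and the C21 side chain both shield the other face.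

**29 from 26; 24 from 20 and 21.** The C21–C22 bond is cut by a Claisen rearrangement that transfers the C17 carbinol configuration to C21 and places the C17=C18 alkene in the same step. A cuprate addition to the corresponding enone would add anti to the lactone ring and give the wrong C21. The cis-fused γ-lactone in 15–26 hides O28 and C13 and makes the bicycle rigid. Reduction and oxidation later release the C13 alcohol and the C27 ketone.

**20 from 15; 15 from 13; 13 from 11 and 12.** C19 is attached by hydroxymethylation of enone 17. The quaternary C15 is set by reductive desymmetrisation of the achiral dione 13, made in one alkylation from 11 and 12.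

## Roads not taken

**Alternative 1:** anodic dearomative spirolactonisation. The cut is C27–O28. Anodic oxidation of (E)-3-(4-hydroxyphenyl)-3-methoxyacrylic acid A1 would give the spiro-dienone tetronate A2 in one step.
- Merits: ring D and the spiro carbon arise at once from a flat, cheap aromatic, with no chemical oxidant. This is far shorter than the fourteen steps to 34.
- Weak points: A2 is achiral, and C27 becomes stereogenic only when the two enone arms are told apart. C15 would then need two carbon groups at a β-carbon next to the spiro centre. C21 needs one more, and the dienone carbonyl (C18) must be homologated to C19. All of this happens on a base-sensitive tetronate, with four centres to be related to one another by untested substrate control.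
- Comparison: for reaching the tetronate, Alternative 1 is better. The chosen plan sets against it that C15 is fixed in its first asymmetric step and that C17, C21 and C27 are each relayed from it by reactions whose facial sense can be argued.

**Alternative 2:** lactone-to-cyclohexene Ireland–Claisen rearrangement. The cut is C9–C36. The silyl ketene acetal of the ring-A-fused δ-lactone A3 would rearrange to decalin acid A4, closing ring B and forming C7=C8.
- Merits: ring A would be a preformed cyclohexane, so the axial C2 methyl could be set by a trans-selective conjugate addition and would not depend on a cycloaddition face. The rearrangement sets C9 and quaternary C36 together by chirality transfer from C7.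
- Weak points: A3 carries five stereocentres and an E-alkenyl chain and would need roughly twice as many steps as 9. The ring contraction must go through a boat transition state. A4 needs two more redox steps to reach the aldehyde.
- Comparison: for C2, Alternative 2 is the safer road, and this is stated plainly. The chosen plan sets against it a seven-step convergent route to 10 from two chiral-pool materials, at the price of a catalyst that must overrule the tether. If that fails for good, A4 is the natural replacement for the decalin half, and the key step is not affected.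

**Alternative 3:** cyclopropane as masked methyl. The cut is C15–C16. Hydroxyl-directed Simmons–Smith cyclopropanation (Et2Zn, CH2I2) of cyclohexenol A5 would give cyclopropyl carbinol A6. Oxidation and reductive opening of the C16–C17 bond would later reveal the methyl group.
- Merits: directed cyclopropanation is reliable and fixes quaternary C15 relative to C18. The tetronate would be made earlier, on a ketone that is not neopentyl, which is easier than step 20 here.
- Weak points: opening the cyclopropyl ketone needs dissolving-metal or SmI2 conditions in the presence of a reducible tetronate. C19 and the whole C21 side chain are still missing in A6, and the sequence is long.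
- Comparison: Alternative 3 is as good for C15 and better for the addition at C27. The chosen plan sets against it that C15 is complete after two steps and that no late reductive step is needed.

Key step: step 31

Assumption: in step 7 the (S)-configured oxazaborolidinium ion is taken to expose the enal face that leads to 10, as it does for other 2-substituted enals; the mirror-image catalyst would be used if the sense proved opposite.

## Route

Step 1
Reactants: 1 methyl (R)-3-hydroxy-2-methylpropanoate
Product: 2 methyl (R)-3-[(tert-butyldimethylsilyl)oxy]-2-methylpropanoate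
Conditions: TBSCl, imidazole, CH2Cl2, 0 °C to rt
Reagents that add atoms: tert-butyldimethylsilyl chloride, CC(C)(C)[Si](C)(C)Cl
Why: Standard silylation of a primary alcohol; the stereocentre (future C10) is not touched.

Step 2
Reactants: 2 methyl (R)-3-[(tert-butyldimethylsilyl)oxy]-2-methylpropanoate
Product: 3 (R)-3-[(tert-butyldimethylsilyl)oxy]-2-methylpropanal
Conditions: iBu2AlH, CH2Cl2, −78 °C
Reagents that add atoms: none
Why: Partial ester reduction through the stable aluminium hemiacetal at low temperature; the aldehyde should be used crude to avoid epimerisation at C10.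

Step 3
Reactants: 3 (R)-3-[(tert-butyldimethylsilyl)oxy]-2-methylpropanal
Product: 4 tert-butyldimethyl{[(2S,3E)-2-methyl-4-(4,4,5,5-tetramethyl-1,3,2-dioxaborolan-2-yl)but-3-en-1-yl]oxy}silane
Conditions: CrCl2, LiI, Cl2CHB(pin), THF, rt
Reagents that add atoms: 2-(dichloromethyl)-4,4,5,5-tetramethyl-1,3,2-dioxaborolane, CC1(C)OB(C(Cl)Cl)OC1(C)C
Why: Takai-type boryl-olefination: a geminal dichromium species adds to the aldehyde and eliminates to the (E)-alkenylboronate under non-basic conditions that should leave C10 intact; this sets the C8=C9 geometry.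

Step 4
Reactants: 5 (S)-citronellal [(3S)-3,7-dimethyloct-6-enal]
Product: 6 (1E,4S)-1-iodo-4,8-dimethylnona-1,7-diene
Conditions: CrCl2, CHI3, THF/dioxane (1:6), 0 °C to rt
Reagents that add atoms: iodoform, IC(I)I
Why: Takai iodo-olefination should give the (E)-vinyl iodide (C6=C7); any Z isomer cannot cyclise in step 7 and is lost there.

Step 5
Reactants: 6 (1E,4S)-1-iodo-4,8-dimethylnona-1,7-diene
Product: 8 (2E,6S,8E)-9-iodo-2,6-dimethylnona-2,8-dienal, via allylic alcohol 7 (not isolated)
Conditions: SeO2 (0.3 equiv), tBuOOH, CH2Cl2, rt; then MnO2, CH2Cl2, rt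
Reagents that add atoms: selenium dioxide, O=[Se]=O; tert-butyl hydroperoxide, CC(C)(C)OO
Why: Selenium dioxide allylic oxidation (ene reaction then [2,3] shift) attacks the (E)-methyl of the electron-rich trisubstituted alkene only, the iodoalkene being deactivated; MnO2 then brings the alcohol/aldehyde mixture to the (E)-enal.

Step 6
Reactants: 8 (2E,6S,8E)-9-iodo-2,6-dimethylnona-2,8-dienal; 4 tert-butyldimethyl{[(2S,3E)-2-methyl-4-(4,4,5,5-tetramethyl-1,3,2-dioxaborolan-2-yl)but-3-en-1-yl]oxy}silane
Product: 9 (2E,6S,8E,10E,12S)-13-[(tert-butyldimethylsilyl)oxy]-2,6,12-trimethyltrideca-2,8,10-trienal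
Conditions: PdCl2[1,1′-bis(diphenylphosphino)ferrocene] (5 mol %), K3PO4 (aq.), THF, rt
Reagents that add atoms: none
Why: Suzuki–Miyaura coupling of an alkenyl iodide with an alkenylboronate forms C7–C8 with retention of both E geometries; the enal has no acidic α-hydrogen and should tolerate the mild base.

Step 7
Reactants: 9 (2E,6S,8E,10E,12S)-13-[(tert-butyldimethylsilyl)oxy]-2,6,12-trimethyltrideca-2,8,10-trienal
Product: 10 (1S,2S,4aS,6S,8aR)-2-[(2S)-1-[(tert-butyldimethylsilyl)oxy]propan-2-yl]-1,6-dimethyl-1,2,4a,5,6,7,8,8a-octahydronaphthalene-1-carbaldehyde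
Conditions: (S)-3,3-diphenyl-1-(2-methylphenyl)tetrahydro-1H,3H-pyrrolo[1,2-c][1,3,2]oxazaborole (20 mol %), HN(SO2CF3)2 (18 mol %), CH2Cl2, −78 to −40 °C
Reagents that add atoms: none
Why: Lewis-acid-catalysed intramolecular Diels–Alder reaction of an (E,E,E)-2-methyl-2,8,10-trienal through the aldehyde-endo transition state, which gives the trans-fused decalin and sets C5, C6, C9 and C36 together (C34 cis to the C10 chain). The face is chosen by the chiral oxazaborolidinium ion and by C10 (silyloxymethyl anti to the forming bond, methyl inside), which together should outvote the tether's wish to keep the C2 methyl equatorial; the C2-axial adduct 10 is expected as the major isomer and its diastereomer is removed by chromatography.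

Step 8
Reactants: 11 2-methylcyclohexane-1,3-dione; 12 ethyl bromoacetate
Product: 13 ethyl 2-(1-methyl-2,6-dioxocyclohexyl)acetate
Conditions: KOtBu, tBuOH, 60 °C
Reagents that add atoms: none
Why: C-Alkylation of the dione enolate with an activated primary halide builds the quaternary carbon (future C15) with its methyl and the C14–C13 arm; some O-alkylation is expected and is separable.

Step 9
Reactants: 13 ethyl 2-(1-methyl-2,6-dioxocyclohexyl)acetate
Product: 15 (3aS,7aS)-3a-methylhexahydro-1-benzofuran-2,4-dione (cis-fused keto lactone), via hydroxy ester 14 (not isolated)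
Conditions: (R)-1-methyl-3,3-diphenyltetrahydro-1H,3H-pyrrolo[1,2-c][1,3,2]oxazaborole (0.2 equiv), BH3·SMe2 (0.6 equiv), THF, −30 °C; then p-toluenesulfonic acid (cat.), toluene, rt
Reagents that add atoms: none
Why: Corey–Bakshi–Shibata desymmetrisation of a 2,2-disubstituted cyclic 1,3-dione: the catalyst fixes the carbinol as (S) and hydride enters anti to the larger ester arm, so only the matched carbonyl should react and the new hydroxyl, cis to the arm, closes the γ-lactone. This sets C15 and a temporary centre at C27 and masks O28 and C13.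

Step 10
Reactants: 15 (3aS,7aS)-3a-methylhexahydro-1-benzofuran-2,4-dione
Product: 17 (3aS,7aS)-3a-methyl-3a,7a-dihydro-1-benzofuran-2,4(3H,7H)-dione, via silyl enol ether 16 (not isolated)
Conditions: Me3SiOTf, Et3N, CH2Cl2, 0 °C; then Pd(OAc)2 (10 mol %), O2 (1 atm), DMSO, 40 °C
Reagents that add atoms: none
Why: Saegusa–Ito dehydrogenation; the ketone can enolise only towards C18 because C15 is quaternary, and soft enolisation should leave the lactone alone.

Step 11
Reactants: 17 (3aS,7aS)-3a-methyl-3a,7a-dihydro-1-benzofuran-2,4(3H,7H)-dione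
Product: 18 (3aS,7aS)-5-(hydroxymethyl)-3a-methyl-3a,7a-dihydro-1-benzofuran-2,4(3H,7H)-dione
Conditions: HCHO (37% aq.), 4-(dimethylamino)pyridine (0.2 equiv), THF/H2O, rt
Reagents that add atoms: formaldehyde, C=O
Why: Morita–Baylis–Hillman hydroxymethylation of a cyclic enone at its α-carbon attaches C19 to C18.

Step 12
Reactants: 18 (3aS,7aS)-5-(hydroxymethyl)-3a-methyl-3a,7a-dihydro-1-benzofuran-2,4(3H,7H)-dione
Product: 19 (3aS,7aS)-5-[(methoxymethoxy)methyl]-3a-methyl-3a,7a-dihydro-1-benzofuran-2,4(3H,7H)-dione
Conditions: MOMCl, iPr2NEt, CH2Cl2, 0 °C to rt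
Reagents that add atoms: chloromethyl methyl ether, COCCl
Why: Standard alkoxymethylation of a primary alcohol; this MOM ether (O20) stays to the last step.

Step 13
Reactants: 19 (3aS,7aS)-5-[(methoxymethoxy)methyl]-3a-methyl-3a,7a-dihydro-1-benzofuran-2,4(3H,7H)-dione
Product: 20 (3aR,4R,7aS)-4-hydroxy-5-[(methoxymethoxy)methyl]-3a-methyl-3a,4,7,7a-tetrahydro-1-benzofuran-2(3H)-one (hydroxyl cis to the lactone ring)
Conditions: NaBH4, CeCl3·7H2O, MeOH, −78 °C
Reagents that add atoms: none
Why: Luche 1,2-reduction; hydride is expected from the convex face of the cis-fused bicycle, anti to the lactone ring, which puts the C17 hydroxyl cis to the C14 arm. The lactone is not reduced at this temperature.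

Step 14
Reactants: 20 (3aR,4R,7aS)-4-hydroxy-5-[(methoxymethoxy)methyl]-3a-methyl-3a,4,7,7a-tetrahydro-1-benzofuran-2(3H)-one; 21 2-methoxypropene
Product: 24 (3aR,6S,7aS)-5-[(methoxymethoxy)methyl]-3a-methyl-6-(2-oxopropyl)-3a,6,7,7a-tetrahydro-1-benzofuran-2(3H)-one, via mixed acetal 22 (not isolated), via isopropenyl ether 23 (not isolated)
Conditions: propionic acid (5 mol %), xylene, 135 °C, sealed tube
Reagents that add atoms: none
Why: Claisen rearrangement of the allyl isopropenyl ether formed in the flask (ketone variant): C21–C22 forms suprafacially on the face that carried the C17 oxygen, so C21 is set cis to the C14 arm while the alkene moves to C17=C18.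

Step 15
Reactants: 24 (3aR,6S,7aS)-5-[(methoxymethoxy)methyl]-3a-methyl-6-(2-oxopropyl)-3a,6,7,7a-tetrahydro-1-benzofuran-2(3H)-one
Product: 25 (3aR,6R,7aS)-6-[(2R)-2-hydroxypropyl]-5-[(methoxymethoxy)methyl]-3a-methyl-3a,6,7,7a-tetrahydro-1-benzofuran-2(3H)-one
Conditions: (S)-1-methyl-3,3-diphenyltetrahydro-1H,3H-pyrrolo[1,2-c][1,3,2]oxazaborole (0.3 equiv), catecholborane, toluene, −78 °C
Reagents that add atoms: none
Why: Corey–Bakshi–Shibata reduction under catalyst control (CH2R as the large group, CH3 as the small one) should give the (R)-carbinol at C23; selectivity for a methyl alkyl ketone is moderate, and the C23 epimer is a diastereomer that chromatography can remove.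

Step 16
Reactants: 25 (3aR,6R,7aS)-6-[(2R)-2-hydroxypropyl]-5-[(methoxymethoxy)methyl]-3a-methyl-3a,6,7,7a-tetrahydro-1-benzofuran-2(3H)-one
Product: 26 bis-MOM lactone (25 with the C23 hydroxyl as MOM ether)
Conditions: MOMCl, iPr2NEt, Bu4NI (cat.), CH2Cl2, rt
Reagents that add atoms: chloromethyl methyl ether, COCCl
Why: Alkoxymethylation of the secondary alcohol (O25); both MOM ethers now match the end-game.

Step 17
Reactants: 26 bis-MOM lactone
Product: 27 2-[(1R,6S)-6-hydroxy-3-[(methoxymethoxy)methyl]-4-[(2R)-2-(methoxymethoxy)propyl]-1-methylcyclohex-2-en-1-yl]ethan-1-ol (C4 side chain cis to the hydroxyethyl arm)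
Conditions: LiAlH4, THF, 0 °C
Reagents that add atoms: none
Why: Hydride reduction of the lactone releases the C13 primary alcohol and the C27 secondary alcohol; acetals and the alkene are inert.

Step 18
Reactants: 27 diol
Product: 28 primary tert-butyldiphenylsilyl ether of 27 (C13 OTBDPS; C27 hydroxyl free)
Conditions: TBDPSCl, imidazole, CH2Cl2, 0 °C
Reagents that add atoms: tert-butyldiphenylsilyl chloride, CC(C)(C)[Si](Cl)(c1ccccc1)c1ccccc1
Why: Silylation should be selective for the primary hydroxyl; the C27 hydroxyl is secondary and next to quaternary C15.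

Step 19
Reactants: 28 primary tert-butyldiphenylsilyl ether
Product: 29 ring C ketone (28 oxidised at C27)
Conditions: Dess–Martin periodinane, NaHCO3, CH2Cl2, rt
Reagents that add atoms: none
Why: Dess–Martin oxidation of a hindered secondary alcohol; the β,γ-alkene cannot move into conjugation because C15 is quaternary.

Step 20
Reactants: 29 ring C ketone; 30 methyl propiolate
Product: 32 propargylic alcohol (methyl 3-substituted prop-2-ynoate on C27; O28 cis to the C14 arm), via lithium methyl propiolate 31 (not isolated)
Conditions: LiN(iPr)2, THF, −78 °C; then 29, −78 to −40 °C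
Reagents that add atoms: none
Why: Acetylide addition to a ketone; axial attack anti to the pseudo-axial C14 arm on C15 and away from the C21 side chain should place the alkyne cis to the C16 methyl and O28 cis to C14, which is the spiro configuration of the target.

Step 21
Reactants: 32 propargylic alcohol
Product: 34 ring C/D spirotetronate methyl ether (4-methoxy-1-oxaspiro[4.5]deca-3,6-dien-2-one core; C13 OTBDPS; O20 and O25 MOM), via methoxyacrylate 33 (not isolated)
Conditions: NaOMe, MeOH, rt to 50 °C
Reagents that add atoms: sodium methoxide, [Na+].[O-]C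
Why: Conjugate addition of methoxide to the ynoate and lactonisation of the tertiary hydroxyl onto the ester give the 4-methoxy-2(5H)-furanone, a known way from ketones to spiro-tetronate methyl ethers.

Step 22
Reactants: 34 ring C/D spirotetronate methyl ether; 10 decalin aldehyde
Product: 36 coupled carbinol (C31–C34 bond; C34 hydroxyl as both epimers; C12 OTBS; C13 OTBDPS), via lithiated tetronate 35 (not isolated)
Conditions: LiN(iPr)2, THF, −78 °C; then 10, −78 to −20 °C
Reagents that add atoms: none
Why: 4-Methoxy-2(5H)-furanones are lithiated at C3 (here C31) by lithium amides, and the vinyl-lithium adds to hindered aldehydes; both C34 epimers converge in step 23.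

Step 23
Reactants: 36 coupled carbinol
Product: 37 seco ketone (3-acyl-4-methoxytetronate; C12 OTBS; C13 OTBDPS)
Conditions: Dess–Martin periodinane, NaHCO3, CH2Cl2, rt
Reagents that add atoms: none
Why: Dess–Martin oxidation of the doubly hindered carbinol to the C34 ketone, the usual second half of tetronate acylation by addition and oxidation.

Step 24
Reactants: 37 seco ketone
Product: 38 seco ketone with free C12 hydroxyl (C13 OTBDPS kept)
Conditions: pyridinium p-toluenesulfonate (0.3 equiv), MeOH, rt
Reagents that add atoms: none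
Why: Mild acid methanolysis removes a primary TBS ether much faster than a primary TBDPS ether and should leave the MOM acetals intact.

Step 25
Reactants: 38 seco ketone with free C12 hydroxyl; 39 thioacetic acid
Product: 40 C12 thioacetate (C13 OTBDPS)
Conditions: PPh3, diisopropyl azodicarboxylate, THF, 0 °C
Reagents that add atoms: none
Why: Mitsunobu substitution of a primary alcohol by thioacetic acid; C12 is not a stereocentre and C10 is not involved.

Step 26
Reactants: 40 C12 thioacetate
Product: 41 C12 thioacetate with free C13 hydroxyl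
Conditions: HF·pyridine, pyridine, THF, 0 °C to rt
Reagents that add atoms: none
Why: Buffered fluoride removes the TBDPS ether; thioester, MOM acetals and the vinylogous ester should be stable to it.

Step 27
Reactants: 41 C12 thioacetate with free C13 hydroxyl
Product: 42 C12 thioacetate C13 mesylate
Conditions: MsCl, Et3N, CH2Cl2, −20 °C
Reagents that add atoms: methanesulfonyl chloride, CS(=O)(=O)Cl
Why: Standard sulfonylation of a primary alcohol; the thioester is not affected.

Step 28
Reactants: 42 C12 thioacetate C13 mesylate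
Product: 44 macrocyclic sulfide (12-membered thiacycle with sulfur between C12 and C13; tetronate methyl ether; O20 and O25 MOM), via thiol 43 (not isolated)
Conditions: K2CO3, MeOH/THF (degassed), 1 mM, rt
Reagents that add atoms: none
Why: Methanolysis of the thioacetate releases the thiolate, which should displace the primary mesylate intramolecularly at high dilution, the standard thioacetate/alkyl sulfonate route to macrocyclic sulfides. Attack on C32 would need an eight-membered ring at a hindered carbon and is expected to be slower.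

Step 29
Reactants: 44 macrocyclic sulfide
Product: 45 macrocyclic sulfone (tetronate methyl ether)
Conditions: (NH4)6Mo7O24·4H2O (0.2 equiv), H2O2 (30%), EtOH, 0 °C to rt
Reagents that add atoms: hydrogen peroxide, OO
Why: Molybdate-catalysed peroxide oxidation takes sulfides to sulfones and leaves unactivated alkenes alone.

Step 30
Reactants: 45 macrocyclic sulfone
Product: 46 macrocyclic sulfone with free acyl tetronic acid
Conditions: LiCl, DMSO, 55 °C; dilute HCl work-up
Reagents that add atoms: none
Why: Chloride dealkylates the O-methyl group of a 3-acyl-4-methoxytetronate by SN2 at carbon, a known unmasking of acyl tetronic acids; the sulfone and the acetals are inert.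

Step 31
Reactants: 46 macrocyclic sulfone with free acyl tetronic acid
Product: 49 bis-MOM ether of the target (E-C12=C13; O20 and O25 MOM), via bromosulfone 47 (not isolated), via episulfone 48 (not isolated)
Conditions: CBr2F2, KOH on Al2O3, tBuOH/CH2Cl2, 0 °C to rt
Reagents that add atoms: none
Why: Ramberg–Bäcklund reaction with halogenation in the flask, the known route from cyclic sulfones to medium and large cycloalkenes. On KOH/Al2O3 one α-methylene of 46 (C13 or C12) is deprotonated and brominated by CBr2F2 to give 47; the α′-carbanion then displaces bromide in a 1,3-elimination (3-exo-tet) to episulfone 48, which loses SO2 cheletropically and leaves the C12=C13 alkene. The 11-membered carbocycle therefore arises by contraction of the preformed 12-membered thiacycle and not by a medium-ring C–C closure, so no dilution is needed. No stereocentre is created; the selectivity needed is the E geometry, which should follow from base-mediated equilibration of the episulfone to its trans isomer before the stereospecific extrusion and from the lower strain of the E-cycloundecene in this bridged frame. Chemoselectivity comes from the substrate: C12 and C13 are the only acidic methylenes, C10 is β to sulfur, C36 and C31 carry no hydrogen, and the tetronic acid is present as its potassium salt, so C32 and C34, each in a 1,5-relationship to one of the carbanions, are not electrophilic. The MOM ethers and both ring alkenes are inert to the base.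

Step 32
Reactants: 49 bis-MOM ether of the target
Product: 50 target CNP0189906.1
Conditions: HCl (2 M aq.), MeOH/THF, 45 °C
Reagents that add atoms: none
Why: Acid-catalysed acetal exchange removes both MOM ethers; the acyl tetronic acid, the isolated alkenes and the primary allylic alcohol should tolerate dilute acid.

## Compound list

1 | methyl (R)-3-hydroxy-2-methylpropanoate | COC(=O)[C@H](C)CO | starting material
2 | methyl (R)-3-[(tert-butyldimethylsilyl)oxy]-2-methylpropanoate | COC(=O)[C@H](C)CO[Si](C)(C)C(C)(C)C | intermediate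
3 | (R)-3-[(tert-butyldimethylsilyl)oxy]-2-methylpropanal | O=C[C@H](C)CO[Si](C)(C)C(C)(C)C | intermediate
4 | tert-butyldimethyl{[(2S,3E)-2-methyl-4-(4,4,5,5-tetramethyl-1,3,2-dioxaborolan-2-yl)but-3-en-1-yl]oxy}silane | CC1(C)OB(/C=C/[C@H](C)CO[Si](C)(C)C(C)(C)C)OC1(C)C | intermediate
5 | (S)-citronellal | C[C@H](CC=O)CCC=C(C)C | starting material
6 | (1E,4S)-1-iodo-4,8-dimethylnona-1,7-diene | C[C@H](C/C=C/I)CCC=C(C)C | intermediate
7 | (2E,6S,8E)-9-iodo-2,6-dimethylnona-2,8-dien-1-ol | C[C@H](C/C=C/I)CC/C=C(\C)CO | intermediate
8 | (2E,6S,8E)-9-iodo-2,6-dimethylnona-2,8-dienal | C[C@H](C/C=C/I)CC/C=C(\C)C=O | intermediate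
9 | (2E,6S,8E,10E,12S)-13-[(tert-butyldimethylsilyl)oxy]-2,6,12-trimethyltrideca-2,8,10-trienal | C[C@H](C/C=C/C=C/[C@H](C)CO[Si](C)(C)C(C)(C)C)CC/C=C(\C)C=O | intermediate
10 | (1S,2S,4aS,6S,8aR)-2-[(2S)-1-[(tert-butyldimethylsilyl)oxy]propan-2-yl]-1,6-dimethyl-1,2,4a,5,6,7,8,8a-octahydronaphthalene-1-carbaldehyde (decalin aldehyde; C12 OTBS) | C[C@H]1CC[C@@H]2[C@H](C=C[C@@H]([C@H](C)CO[Si](C)(C)C(C)(C)C)[C@@]2(C)C=O)C1 | intermediate
11 | 2-methylcyclohexane-1,3-dione | CC1C(=O)CCCC1=O | starting material
12 | ethyl bromoacetate | CCOC(=O)CBr | starting material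
13 | ethyl 2-(1-methyl-2,6-dioxocyclohexyl)acetate | CCOC(=O)CC1(C)C(=O)CCCC1=O | intermediate
14 | ethyl 2-[(1S,2S)-2-hydroxy-1-methyl-6-oxocyclohexyl]acetate | CCOC(=O)C[C@]1(C)C(=O)CCC[C@@H]1O | intermediate
15 | (3aS,7aS)-3a-methylhexahydro-1-benzofuran-2,4-dione | O=C1C[C@]2(C)C(=O)CCC[C@@H]2O1 | intermediate
16 | (3aS,7aS)-3a-methyl-4-[(trimethylsilyl)oxy]-3a,6,7,7a-tetrahydro-1-benzofuran-2(3H)-one | O=C1C[C@]2(C)C(O[Si](C)(C)C)=CCC[C@@H]2O1 | intermediate
17 | (3aS,7aS)-3a-methyl-3a,7a-dihydro-1-benzofuran-2,4(3H,7H)-dione | O=C1C[C@]2(C)C(=O)C=CC[C@@H]2O1 | intermediate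
18 | (3aS,7aS)-5-(hydroxymethyl)-3a-methyl-3a,7a-dihydro-1-benzofuran-2,4(3H,7H)-dione | O=C1C[C@]2(C)C(=O)C(CO)=CC[C@@H]2O1 | intermediate
19 | (3aS,7aS)-5-[(methoxymethoxy)methyl]-3a-methyl-3a,7a-dihydro-1-benzofuran-2,4(3H,7H)-dione | O=C1C[C@]2(C)C(=O)C(COCOC)=CC[C@@H]2O1 | intermediate
20 | (3aR,4R,7aS)-4-hydroxy-5-[(methoxymethoxy)methyl]-3a-methyl-3a,4,7,7a-tetrahydro-1-benzofuran-2(3H)-one | O=C1C[C@]2(C)[C@H](O)C(COCOC)=CC[C@@H]2O1 | intermediate
21 | 2-methoxypropene | COC(C)=C | starting material
22 | mixed acetal of 20 (C17 O–C(CH3)2–OCH3) | O=C1C[C@]2(C)[C@H](OC(C)(C)OC)C(COCOC)=CC[C@@H]2O1 | intermediate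
23 | isopropenyl ether of 20 | O=C1C[C@]2(C)[C@H](OC(C)=C)C(COCOC)=CC[C@@H]2O1 | intermediate
24 | (3aR,6S,7aS)-5-[(methoxymethoxy)methyl]-3a-methyl-6-(2-oxopropyl)-3a,6,7,7a-tetrahydro-1-benzofuran-2(3H)-one | O=C1C[C@]2(C)C=C(COCOC)[C@H](CC(C)=O)C[C@@H]2O1 | intermediate
25 | (3aR,6R,7aS)-6-[(2R)-2-hydroxypropyl]-5-[(methoxymethoxy)methyl]-3a-methyl-3a,6,7,7a-tetrahydro-1-benzofuran-2(3H)-one | O=C1C[C@]2(C)C=C(COCOC)[C@H](C[C@@H](C)O)C[C@@H]2O1 | intermediate
26 | bis-MOM lactone (25 with O25 as MOM ether) | O=C1C[C@]2(C)C=C(COCOC)[C@H](C[C@@H](C)OCOC)C[C@@H]2O1 | intermediate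
27 | 2-[(1R,6S)-6-hydroxy-3-[(methoxymethoxy)methyl]-4-[(2R)-2-(methoxymethoxy)propyl]-1-methylcyclohex-2-en-1-yl]ethan-1-ol (C4 side chain cis to the hydroxyethyl arm) | OCC[C@]1(C)C=C(COCOC)[C@H](C[C@@H](C)OCOC)C[C@@H]1O | intermediate
28 | primary tert-butyldiphenylsilyl ether of 27 (C13 OTBDPS) | CC(C)(C)[Si](c1ccccc1)(c1ccccc1)OCC[C@]2(C)C=C(COCOC)[C@H](C[C@@H](C)OCOC)C[C@@H]2O | intermediate
29 | ring C ketone (C27 ketone) | CC(C)(C)[Si](c1ccccc1)(c1ccccc1)OCC[C@]2(C)C=C(COCOC)[C@H](C[C@@H](C)OCOC)CC2=O | intermediate
30 | methyl propiolate | C#CC(=O)OC | starting material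
31 | lithium methyl propiolate | [Li]C#CC(=O)OC | intermediate
32 | propargylic alcohol (alkyne on C27 cis to the C16 methyl) | CC(C)(C)[Si](c1ccccc1)(c1ccccc1)OCC[C@]2(C)C=C(COCOC)[C@H](C[C@@H](C)OCOC)C[C@@]2(O)C#CC(=O)OC | intermediate
33 | methyl (E)-3-methoxyacrylate adduct of 32 (hydroxyl-bearing carbon cis to the ester) | CC(C)(C)[Si](c1ccccc1)(c1ccccc1)OCC[C@]2(C)C=C(COCOC)[C@H](C[C@@H](C)OCOC)C[C@@]2(O)/C(OC)=C\C(=O)OC | intermediate
34 | ring C/D spirotetronate methyl ether | CC(C)(C)[Si](c1ccccc1)(c1ccccc1)OCC[C@]2(C)C=C(COCOC)[C@H](C[C@@H](C)OCOC)C[C@]23OC(=O)C=C3OC | intermediate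
35 | C31-lithiated spirotetronate | CC(C)(C)[Si](c1ccccc1)(c1ccccc1)OCC[C@]2(C)C=C(COCOC)[C@H](C[C@@H](C)OCOC)C[C@]23OC(=O)C([Li])=C3OC | intermediate
36 | coupled carbinol (C34 OH, both epimers) | CC(C)(C)[Si](c1ccccc1)(c1ccccc1)OCC[C@]4(C)C=C(COCOC)[C@H](C[C@@H](C)OCOC)C[C@]45OC(=O)C(=C5OC)C(O)[C@]2(C)[C@H]([C@H](C)CO[Si](C)(C)C(C)(C)C)C=C[C@@H]3C[C@@H](C)CC[C@@H]23 | intermediate
37 | seco ketone (C12 OTBS; C13 OTBDPS) | CC(C)(C)[Si](c1ccccc1)(c1ccccc1)OCC[C@]4(C)C=C(COCOC)[C@H](C[C@@H](C)OCOC)C[C@]45OC(=O)C(=C5OC)C(=O)[C@]2(C)[C@H]([C@H](C)CO[Si](C)(C)C(C)(C)C)C=C[C@@H]3C[C@@H](C)CC[C@@H]23 | intermediate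
38 | seco ketone with free C12 hydroxyl | CC(C)(C)[Si](c1ccccc1)(c1ccccc1)OCC[C@]4(C)C=C(COCOC)[C@H](C[C@@H](C)OCOC)C[C@]45OC(=O)C(=C5OC)C(=O)[C@]2(C)[C@H]([C@H](C)CO)C=C[C@@H]3C[C@@H](C)CC[C@@H]23 | intermediate
39 | thioacetic acid | CC(=O)S | starting material
40 | C12 thioacetate (C13 OTBDPS) | CC(C)(C)[Si](c1ccccc1)(c1ccccc1)OCC[C@]4(C)C=C(COCOC)[C@H](C[C@@H](C)OCOC)C[C@]45OC(=O)C(=C5OC)C(=O)[C@]2(C)[C@H]([C@H](C)CSC(C)=O)C=C[C@@H]3C[C@@H](C)CC[C@@H]23 | intermediate
41 | C12 thioacetate with free C13 hydroxyl | OCC[C@]4(C)C=C(COCOC)[C@H](C[C@@H](C)OCOC)C[C@]45OC(=O)C(=C5OC)C(=O)[C@]2(C)[C@H]([C@H](C)CSC(C)=O)C=C[C@@H]3C[C@@H](C)CC[C@@H]23 | intermediate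
42 | C12 thioacetate C13 mesylate | CS(=O)(=O)OCC[C@]4(C)C=C(COCOC)[C@H](C[C@@H](C)OCOC)C[C@]45OC(=O)C(=C5OC)C(=O)[C@]2(C)[C@H]([C@H](C)CSC(C)=O)C=C[C@@H]3C[C@@H](C)CC[C@@H]23 | intermediate
43 | C12 thiol C13 mesylate | CS(=O)(=O)OCC[C@]4(C)C=C(COCOC)[C@H](C[C@@H](C)OCOC)C[C@]45OC(=O)C(=C5OC)C(=O)[C@]2(C)[C@H]([C@H](C)CS)C=C[C@@H]3C[C@@H](C)CC[C@@H]23 | intermediate
44 | macrocyclic sulfide (tetronate methyl ether) | C[C@H]1CC[C@@H]2[C@H](C=C[C@H]3[C@H](C)CSCC[C@]4(C)C=C(COCOC)[C@H](C[C@@H](C)OCOC)C[C@]45OC(=O)C(=C5OC)C(=O)[C@@]23C)C1 | intermediate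
45 | macrocyclic sulfone (tetronate methyl ether) | C[C@H]1CC[C@@H]2[C@H](C=C[C@H]3[C@H](C)CS(=O)(=O)CC[C@]4(C)C=C(COCOC)[C@H](C[C@@H](C)OCOC)C[C@]45OC(=O)C(=C5OC)C(=O)[C@@]23C)C1 | intermediate
46 | macrocyclic sulfone with free acyl tetronic acid | C[C@H]1CC[C@@H]2[C@H](C=C[C@H]3[C@H](C)CS(=O)(=O)CC[C@]4(C)C=C(COCOC)[C@H](C[C@@H](C)OCOC)C[C@]45OC(=O)C(=C5O)C(=O)[C@@]23C)C1 | intermediate
47 | α-bromosulfone (bromine on C13, either epimer) | C[C@H]1CC[C@@H]2[C@H](C=C[C@H]3[C@H](C)CS(=O)(=O)C(Br)C[C@]4(C)C=C(COCOC)[C@H](C[C@@H](C)OCOC)C[C@]45OC(=O)C(=C5O)C(=O)[C@@]23C)C1 | intermediate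
48 | trans-episulfone across C12 and C13 (one of the two trans isomers drawn) | C[C@H]1CC[C@@H]2[C@H](C=C[C@H]3[C@H](C)[C@@H]6[C@H](S6(=O)=O)C[C@]4(C)C=C(COCOC)[C@H](C[C@@H](C)OCOC)C[C@]45OC(=O)C(=C5O)C(=O)[C@@]23C)C1 | intermediate
49 | bis-MOM ether of the target | C[C@H]1CC[C@@H]2[C@H](C=C[C@H]3[C@H](C)/C=C/C[C@]4(C)C=C(COCOC)[C@H](C[C@@H](C)OCOC)C[C@]45OC(=O)C(=C5O)C(=O)[C@@]23C)C1 | intermediate
50 | CNP0189906.1 | C[C@H]1CC[C@@H]2[C@H](C=C[C@H]3[C@H](C)/C=C/C[C@]4(C)C=C(CO)[C@H](C[C@@H](C)O)C[C@]45OC(=O)C(=C5O)C(=O)[C@@]23C)C1 | target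

## Step count and risks

Total: 32 steps. Longest linear sequence: 25 steps (11 to 50, steps 8–32).

**Step 31 (key step).** Most likely failure: loss of E/Z control, with extrusion from the cis episulfone before it equilibrates, or slow α-bromination that lets hydroxide degrade the substrate. Fallback, from 44 to 49: the halogen is put in at the sulfide level and the extrusion is run as its own anhydrous step. N-Chlorosuccinimide chlorinates 44 at an α-methylene to the α-chlorosulfide F1. Molybdate/H2O2 oxidises it to the α-chlorosulfone F2. LiCl in DMSO frees the tetronic acid α-chlorosulfone F3. KOtBu in THF at −78 °C, a base strong enough to epimerise the episulfone, then gives 49.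

**Step 7.** Most likely failure: poor facial selectivity, the tether keeping its C2 methyl equatorial against catalyst and C10. Fallback, from 6 to 10: iminium catalysis on the α-unsubstituted enal, with the quaternary methyl added afterwards. Ozonolysis of the prenyl alkene of 6 (O3, then Me2S) gives aldehyde F4. Wittig reaction with (triphenylphosphoranylidene)acetaldehyde gives enal F5. Suzuki–Miyaura coupling with 4 gives trienal F6. Cycloaddition catalysed by (2R,5R)-5-benzyl-2-tert-butyl-3-methylimidazolidin-4-one trifluoroacetate gives the decalin aldehyde F7. C-Methylation of its potassium enolate (KOtBu, MeI), anti to the C10 chain, gives 10. The tether bias remains in this variant too; if both fail, the decalin of Alternative 2 is the replacement.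

**Step 28.** Most likely failure: intermolecular S-alkylation, or attack of the thiolate on the acyl tetronate (C32 or the O-methyl group) in place of the mesylate. Fallback, from 42 to 46: the tetronate is ionised first. LiCl in DMSO demethylates 42 and turns the mesylate into the chloride, giving chloro tetronic acid F8. K2CO3 with NaI in MeOH/THF at high dilution closes the macrocyclic sulfide F9 on the unreactive tetronate anion. Molybdate/H2O2 then gives 46.

**Step 13.** Most likely failure: hydride delivery from the concave face, giving the C17 epimer and, after step 14, the wrong C21. Fallback, from 19 to 20: if the epimeric alcohol F10 is the main product, Mitsunobu esterification with 4-nitrobenzoic acid inverts C17 to the ester F11, and methanolysis (K2CO3, MeOH) gives 20. Competing SN2′ attack is the risk of this inversion.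

**Step 15.** Most likely failure: low diastereoselectivity at C23. Fallback, from 24 to 25: NaBH4 reduction gives 25 and its C23 epimer F12. After separation, Mitsunobu inversion of F12 with 4-nitrobenzoic acid gives the ester F13, and methanolysis gives 25.

## Further compounds

F1 | step 31 | α-chlorosulfide of 44 (chlorine on C13) | C[C@H]1CC[C@@H]2[C@H](C=C[C@H]3[C@H](C)CSC(Cl)C[C@]4(C)C=C(COCOC)[C@H](C[C@@H](C)OCOC)C[C@]45OC(=O)C(=C5OC)C(=O)[C@@]23C)C1
F2 | step 31 | α-chlorosulfone (tetronate methyl ether) | C[C@H]1CC[C@@H]2[C@H](C=C[C@H]3[C@H](C)CS(=O)(=O)C(Cl)C[C@]4(C)C=C(COCOC)[C@H](C[C@@H](C)OCOC)C[C@]45OC(=O)C(=C5OC)C(=O)[C@@]23C)C1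
F3 | step 31 | α-chlorosulfone with free acyl tetronic acid | C[C@H]1CC[C@@H]2[C@H](C=C[C@H]3[C@H](C)CS(=O)(=O)C(Cl)C[C@]4(C)C=C(COCOC)[C@H](C[C@@H](C)OCOC)C[C@]45OC(=O)C(=C5O)C(=O)[C@@]23C)C1
F4 | step 7 | (4S,6E)-7-iodo-4-methylhept-6-enal | C[C@H](C/C=C/I)CCC=O
F5 | step 7 | (2E,6S,8E)-9-iodo-6-methylnona-2,8-dienal | C[C@H](C/C=C/I)CC/C=C/C=O
F6 | step 7 | (2E,6S,8E,10E,12S)-13-[(tert-butyldimethylsilyl)oxy]-6,12-dimethyltrideca-2,8,10-trienal | C[C@H](C/C=C/C=C/[C@H](C)CO[Si](C)(C)C(C)(C)C)CC/C=C/C=O
F7 | step 7 | decalin aldehyde lacking the C37 methyl (C36–H, aldehyde cis to the C10 chain) | C[C@H]1CC[C@@H]2[C@H](C=C[C@@H]([C@H](C)CO[Si](C)(C)C(C)(C)C)[C@H]2C=O)C1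
F8 | step 28 | C13 chloride C12 thioacetate with free acyl tetronic acid | ClCC[C@]4(C)C=C(COCOC)[C@H](C[C@@H](C)OCOC)C[C@]45OC(=O)C(=C5O)C(=O)[C@]2(C)[C@H]([C@H](C)CSC(C)=O)C=C[C@@H]3C[C@@H](C)CC[C@@H]23
F9 | step 28 | macrocyclic sulfide with free acyl tetronic acid | C[C@H]1CC[C@@H]2[C@H](C=C[C@H]3[C@H](C)CSCC[C@]4(C)C=C(COCOC)[C@H](C[C@@H](C)OCOC)C[C@]45OC(=O)C(=C5O)C(=O)[C@@]23C)C1
F10 | step 13 | C17 epimer of 20 (hydroxyl trans to the lactone ring) | O=C1C[C@]2(C)[C@@H](O)C(COCOC)=CC[C@@H]2O1
F11 | step 13 | 4-nitrobenzoate of 20 | O=C1C[C@]2(C)[C@H](OC(=O)c3ccc(cc3)[N+](=O)[O-])C(COCOC)=CC[C@@H]2O1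
F12 | step 15 | C23 epimer of 25 ((2S)-2-hydroxypropyl) | O=C1C[C@]2(C)C=C(COCOC)[C@H](C[C@H](C)O)C[C@@H]2O1
F13 | step 15 | 4-nitrobenzoate of 25 | O=C1C[C@]2(C)C=C(COCOC)[C@H](C[C@@H](C)OC(=O)c3ccc(cc3)[N+](=O)[O-])C[C@@H]2O1
A1 | alternative 1 | (E)-3-(4-hydroxyphenyl)-3-methoxyacrylic acid | CO/C(=C/C(=O)O)c1ccc(O)cc1
A2 | alternative 1 | 4-methoxy-1-oxaspiro[4.5]deca-3,6,9-triene-2,8-dione | COC1=CC(=O)OC12C=CC(=O)C=C2
A3 | alternative 2 | ring-A-fused δ-lactone (C34 carbonyl, ring oxygen on C7, E-alkenyl on C7; C36 configuration open, lost on enolisation) | C[C@H]1CC[C@@H]2[C@@H](C1)[C@H](/C=C/[C@H](C)CO[Si](C)(C)C(C)(C)C)OC(=O)C2C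
A4 | alternative 2 | decalin C34 carboxylic acid | C[C@H]1CC[C@@H]2[C@H](C=C[C@@H]([C@H](C)CO[Si](C)(C)C(C)(C)C)[C@@]2(C)C(=O)O)C1
A5 | alternative 3 | spirotetronate cyclohexenol with the C15=C17 alkene and C18 hydroxyl | COc1ccc(COCCC2=C[C@@H](O)CC[C@]23OC(=O)C=C3OC)cc1
A6 | alternative 3 | cyclopropyl carbinol with quaternary C15 | COc1ccc(COCC[C@@]24C[C@H]4[C@@H](O)CC[C@]23OC(=O)C=C3OC)cc1
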